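**Retrosynthetic overview**
- Feature: ring C (O1, C2, C3, C4=O, C4a, C8a) is read as the furanone ring of a 2-arylbenzofuran-3-one (O1, C2, C4, C4a, C8a) enlarged by the one carbon C3, placed between C2 and the carbonyl carbon C4.
- 15 ⇐ MOM ether 14 ⇐ cyclopropanol 12: base-induced cleavage of the internal cyclopropane bond with invertive protonation at C2 (ring C is formed last, step 9).
- 12 ⇐ silyloxycyclopropane 11 ⇐ 3-silyloxybenzofuran 9 + CH2I2 10: enantioselective Simmons–Smith methylene transfer to the furan C2=C3 bond (cyclopropane formed in step 7).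
- 9 ⇐ benzyl ether ester 7 by anionic cyclisation onto the ester and O-silylation (furan ring formed in step 6) ⇐ salicylate 2 + benzylic bromide 6.
- 2 ⇐ acid 1; 6 ⇐ aldehyde 3 by MOM protection, reduction and bromination; rings A and B are bought.

Key step: step 7

Assumption: the antipode of the dipeptide ligand that delivers CH2 to the required face cannot be predicted for this substrate class; the sense of induction with Boc-Val-Pro-OMe is to be established in a test run.

**Step 1**
Reactants: 1 2-hydroxy-3,4-dimethoxybenzoic acid
Product: 2 methyl 2-hydroxy-3,4-dimethoxybenzoate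
Conditions: MeOH, H2SO4 (cat.), reflux
Reagents that add atoms: methanol (CO)
Why: Fischer esterification converts the acid to the methyl ester, and the hydrogen-bonded phenol is not alkylated under acid catalysis.

**Step 2**
Reactants: 3 3-hydroxy-4,5-dimethoxybenzaldehyde
Product: 4 3,4-dimethoxy-5-(methoxymethoxy)benzaldehyde
Conditions: MOMCl, iPr2NEt, CH2Cl2, 0 °C → rt
Reagents that add atoms: chloromethyl methyl ether (COCCl)
Why: O-alkylation of the phenol (Williamson-type acetal formation) gives a MOM ether that should withstand hydride, LDA, the zinc carbenoid, fluoride and alkoxide.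

**Step 3**
Reactants: 4 3,4-dimethoxy-5-(methoxymethoxy)benzaldehyde
Product: 5 [3,4-dimethoxy-5-(methoxymethoxy)phenyl]methanol
Conditions: NaBH4, MeOH, 0 °C
Reagents that add atoms: none
Why: Borohydride reduction of the aryl aldehyde to the benzylic alcohol leaves the acetal and the methyl ethers untouched.

**Step 4**
Reactants: 5 [3,4-dimethoxy-5-(methoxymethoxy)phenyl]methanol
Product: 6 5-(bromomethyl)-1,2-dimethoxy-3-(methoxymethoxy)benzene
Conditions: CBr4, PPh3, CH2Cl2, 0 °C; used without storage
Reagents that add atoms: tetrabromomethane (BrC(Br)(Br)Br)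
Why: The Appel reaction brominates the primary benzylic alcohol under neutral conditions, so no HBr is present to cleave the MOM ether.

**Step 5**
Reactants: 2 methyl 2-hydroxy-3,4-dimethoxybenzoate; 6 5-(bromomethyl)-1,2-dimethoxy-3-(methoxymethoxy)benzene
Product: 7 methyl 2-{[3,4-dimethoxy-5-(methoxymethoxy)phenyl]methoxy}-3,4-dimethoxybenzoate
Conditions: K2CO3, DMF, rt → 50 °C
Reagents that add atoms: none
Why: Williamson ether synthesis, in which the salicylate phenoxide displaces the reactive benzylic bromide by SN2.

**Step 6**
Reactants: 7 methyl 2-{[3,4-dimethoxy-5-(methoxymethoxy)phenyl]methoxy}-3,4-dimethoxybenzoate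
Product: 9 2-[3,4-dimethoxy-5-(methoxymethoxy)phenyl]-6,7-dimethoxy-3-(triethylsilyloxy)benzofuran, via lithium benzofuran-3-olate 8 (not isolated)
Conditions: LDA (2.5 equiv), THF, −78 → −30 °C; then Et3SiCl (2.5 equiv), −78 → 0 °C; NaHCO3 work-up, Et3N-deactivated silica
Reagents that add atoms: chlorotriethylsilane (CC[Si](Cl)(CC)CC)
Why: Anionic cyclisation (intramolecular Claisen-type acylation, 5-exo-trig), in which the ester-directed benzylic lithiation next to the aryloxy oxygen is followed by attack on the neighbouring ester, the ketone is deprotonated at once to the aromatic benzofuranolate, and O-silylation traps the air-sensitive benzofuranone as its silyl enol ether.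

**Step 7**
Reactants: 9 2-[3,4-dimethoxy-5-(methoxymethoxy)phenyl]-6,7-dimethoxy-3-(triethylsilyloxy)benzofuran; 10 diiodomethane
Product: 11 (1aR,6bR)-1a-[3,4-dimethoxy-5-(methoxymethoxy)phenyl]-3,4-dimethoxy-6b-(triethylsilyloxy)-1a,6b-dihydro-1H-cyclopropa[b]benzofuran (cis-fused; methoxy groups on the two benzo carbons next to the ring oxygen)
Conditions: Et2Zn, CH2I2, Boc-Val-Pro-OMe (0.25 equiv; the enantiomer, D,D or L,L, that delivers 1aR,6bR), ethyl methoxyacetate, CH2Cl2, −40 → 0 °C; pyridine quench; Et3N-deactivated silica
Reagents that add atoms: diiodomethane 10 (ICI)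
Why: Proposed new method: the C2=C3 bond of 9 carries two oxygen donors (ring O1 and the silyloxy group) and only the small aromatic stabilisation of a furan ring, so it should behave toward the electrophilic zinc carbenoid as a tetrasubstituted silyl enol ether, and CH2 is transferred in a concerted butterfly transition state that forms the C2–CH2 and C3–CH2 bonds (the future C2–C3 and C3–C4 bonds of the flavanone) in one event. The closest known reactions are the dipeptide-mediated asymmetric Simmons–Smith cyclopropanation of aryl-substituted silyl enol ethers and carbenoid cyclopropanations of benzofurans; their combination on a 3-silyloxybenzofuran is untested. The cyclopropane is closed by an intermolecular concerted syn [2+1] addition, so its fusion to the dihydrofuran ring is necessarily cis. Both stereocentres (C1a and C6b) are set together by the face of CH2 delivery, which is controlled by the zinc carbenoid bound to the deprotonated Boc-NH of the dipeptide; delivery to the face that is Si at both C2 and C3 of the benzofuran gives (1aR,6bR). The step needs chemoselectivity for the enol ether double bond over the two electron-rich benzene rings, which the double oxygen activation of C2=C3 secures, and it needs the ligand-bound carbenoid to outrun the unligated one, which low temperature and the Lewis-basic ester additive support. The pyridine quench removes ZnI2 before it can open the silyloxycyclopropane.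

**Step 8**
Reactants: 11 the (1aR,6bR)-silyloxycyclopropane
Product: 12 (1aR,6bR)-1a-[3,4-dimethoxy-5-(methoxymethoxy)phenyl]-3,4-dimethoxy-1,1a-dihydro-6bH-cyclopropa[b]benzofuran-6b-ol
Conditions: TBAF, AcOH, THF, 0 °C; pH 7 work-up, crude used directly
Reagents that add atoms: none
Why: Fluoride-mediated desilylation buffered with acetic acid releases the cyclopropanol as the neutral alcohol and not as the alkoxide, so neither stereocentre is touched and no uncontrolled ring opening should start.

**Step 9**
Reactants: 12 the (1aR,6bR)-cyclopropanol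
Product: 14 (2S)-2-[3,4-dimethoxy-5-(methoxymethoxy)phenyl]-7,8-dimethoxy-2,3-dihydro-4H-chromen-4-one, via potassium cyclopropanolate 13 (not isolated)
Conditions: KOtBu (0.2 equiv), CF3CH2OH, THF, −30 → 0 °C; AcOH quench at −30 °C
Reagents that add atoms: none
Why: Proposed new method: the catalytic trifluoroethoxide generates a little of the cyclopropanolate, whose oxyanion pushes open the internal C1a–C6b bond (the only cleavage that places charge on a benzylic, aryloxy-substituted carbon and relieves the bicyclo[3.1.0] strain) while CF3CH2OH protonates C1a from the side opposite to the departing carbon (SE2, inversion), which turns (1aR,6bR) into 2S and closes ring C by one-carbon expansion; the closest known reaction is the base-catalysed homoketonisation of 2-arylcyclopropanols and cage cyclopropanols, which protonates the carbanionic carbon with inversion, but it has not been shown on a 2-oxabicyclo[3.1.0] cyclopropanol or used to set a flavanone stereocentre, and the cold, weakly basic buffer is chosen so that the product is not enolised and opened to the chalcone.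

**Step 10**
Reactants: 14 the (2S)-MOM-protected flavanone
Product: 15 (2S)-2-(3-hydroxy-4,5-dimethoxyphenyl)-7,8-dimethoxy-2,3-dihydro-4H-chromen-4-one
Conditions: HCl (2 M in MeOH), rt
Reagents that add atoms: none
Why: Acid-catalysed acetal cleavage (transacetalisation to methanol) frees the phenol, and C2 should hold its configuration because flavanones racemise through base-induced ring opening and the ring B hydroxyl is meta to C2, so no quinone methide path exists.

**Compound list**
1 | 2-hydroxy-3,4-dimethoxybenzoic acid | COc1ccc(C(=O)O)c(O)c1OC | starting material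
2 | methyl 2-hydroxy-3,4-dimethoxybenzoate | COc1ccc(C(=O)OC)c(O)c1OC | intermediate
3 | 3-hydroxy-4,5-dimethoxybenzaldehyde | COc1cc(C=O)cc(O)c1OC | starting material
4 | 3,4-dimethoxy-5-(methoxymethoxy)benzaldehyde | COc1cc(C=O)cc(OCOC)c1OC | intermediate
5 | [3,4-dimethoxy-5-(methoxymethoxy)phenyl]methanol | COc1cc(CO)cc(OCOC)c1OC | intermediate
6 | 5-(bromomethyl)-1,2-dimethoxy-3-(methoxymethoxy)benzene | COc1cc(CBr)cc(OCOC)c1OC | intermediate
7 | methyl 2-{[3,4-dimethoxy-5-(methoxymethoxy)phenyl]methoxy}-3,4-dimethoxybenzoate | COc1ccc(C(=O)OC)c(OCc2cc(OC)c(OC)c(OCOC)c2)c1OC | intermediate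
8 | lithium 2-[3,4-dimethoxy-5-(methoxymethoxy)phenyl]-6,7-dimethoxybenzofuran-3-olate | [Li+].[O-]c1c(-c2cc(OC)c(OC)c(OCOC)c2)oc2c(OC)c(OC)ccc12 | intermediate (not isolated)
9 | 2-[3,4-dimethoxy-5-(methoxymethoxy)phenyl]-6,7-dimethoxy-3-(triethylsilyloxy)benzofuran | COc1cc(-c2oc3c(OC)c(OC)ccc3c2O[Si](CC)(CC)CC)cc(OCOC)c1OC | intermediate
10 | diiodomethane | ICI | starting material
11 | (1aR,6bR)-1a-[3,4-dimethoxy-5-(methoxymethoxy)phenyl]-3,4-dimethoxy-6b-(triethylsilyloxy)-1a,6b-dihydro-1H-cyclopropa[b]benzofuran | COc1cc([C@]23C[C@@]2(O[Si](CC)(CC)CC)c2ccc(OC)c(OC)c2O3)cc(OCOC)c1OC | intermediate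
12 | (1aR,6bR)-1a-[3,4-dimethoxy-5-(methoxymethoxy)phenyl]-3,4-dimethoxy-1,1a-dihydro-6bH-cyclopropa[b]benzofuran-6b-ol | COc1cc([C@]23C[C@@]2(O)c2ccc(OC)c(OC)c2O3)cc(OCOC)c1OC | intermediate
13 | potassium (1aR,6bR)-1a-[3,4-dimethoxy-5-(methoxymethoxy)phenyl]-3,4-dimethoxy-1,1a-dihydro-6bH-cyclopropa[b]benzofuran-6b-olate | [K+].COc1cc([C@]23C[C@@]2([O-])c2ccc(OC)c(OC)c2O3)cc(OCOC)c1OC | intermediate (not isolated)
14 | (2S)-2-[3,4-dimethoxy-5-(methoxymethoxy)phenyl]-7,8-dimethoxy-2,3-dihydro-4H-chromen-4-one | COc1cc([C@@H]2CC(=O)c3ccc(OC)c(OC)c3O2)cc(OCOC)c1OC | intermediate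
15 | (2S)-2-(3-hydroxy-4,5-dimethoxyphenyl)-7,8-dimethoxy-2,3-dihydro-4H-chromen-4-one | COc1cc([C@@H]2CC(=O)c3ccc(OC)c(OC)c3O2)cc(O)c1OC | target

**Step count**
Total: 10 steps. Longest linear sequence: 9 steps (3 → 15, steps 2 to 10).

**Steps most likely to fail**

Step 7. The carbenoid may not engage the hindered, tetrasubstituted and partly aromatic C2=C3 bond. The unligated carbenoid may compete, so that CH2 reaches both faces. ZnI2 may desilylate or open the product. The fallback uses known chemistry and sets out from aldehyde 4. Claisen–Schmidt condensation with commercial 1-(2-hydroxy-3,4-dimethoxyphenyl)ethanone (CC(=O)c1ccc(OC)c(OC)c1O; KOH, EtOH, rt) should give the chalcone (E)-1-(2-hydroxy-3,4-dimethoxyphenyl)-3-[3,4-dimethoxy-5-(methoxymethoxy)phenyl]prop-2-en-1-one F1. Oxa-Michael ring closure (NaOAc, EtOH, reflux) should give the racemic flavanone F2. Preparative HPLC on a chiral stationary phase separates 14 from its (2R)-enantiomer F3, which is returned to the NaOAc equilibration and recycled. The fallback comes back to the route at 14, before step 10.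

Step 9. A planarised benzylic carbanion may be protonated from both faces or from the front. The base may also equilibrate the product with the ring-opened chalcone and erode the configuration at C2, or the external cyclopropane bond may break instead. The fallback sets out from silyloxycyclopropane 11 and uses the known oxidative ring expansion of silyloxycyclopropanes (Ito–Saegusa type; FeCl3, NaOAc, DMF, 0 °C → rt). The internal bond breaks to the benzylic, oxygen-substituted radical, which is oxidised further and loses a proton, to give the flavone 2-[3,4-dimethoxy-5-(methoxymethoxy)phenyl]-7,8-dimethoxy-4H-chromen-4-one F4. Enantioselective hydrogenation of flavones is known with the chiral ruthenium N-heterocyclic carbene catalyst formed from [Ru(cod)(2-methylallyl)2], the chiral imidazolinium salt SINpEt·HBF4 and KOtBu under H2. With the ligand antipode for the 2S series it should give 14 together with the over-reduced (2S,4S)-flavan-4-ol F5. Dess–Martin oxidation of the mixture (NaHCO3, CH2Cl2) converges on 14, where the fallback rejoins the route.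

Step 6. The α-aryloxybenzyllithium may undergo [1,2]-Wittig rearrangement before it acylates. Deprotonation of the electron-rich benzylic CH2 may be so slow that the base attacks the ester, and silylation may occur on carbon. The fallback sets out from bromide 6 and makes the C2–C3 bond at the aldehyde oxidation level. Tetrahydrothiophene (acetone, rt) should give 1-{[3,4-dimethoxy-5-(methoxymethoxy)phenyl]methyl}tetrahydrothiophenium bromide F6. Its ylide (KOH, MeCN, 0 °C → rt) adds to commercial 2-hydroxy-3,4-dimethoxybenzaldehyde (COc1ccc(C=O)c(O)c1OC). The neighbouring phenoxide then closes the ring, as in the known sulfur-ylide route from salicylaldehydes to 2,3-dihydrobenzofuran-3-ols, to give 2-[3,4-dimethoxy-5-(methoxymethoxy)phenyl]-6,7-dimethoxy-2,3-dihydrobenzofuran-3-ol F7. It is a racemic diastereomer mixture, and both centres are lost in what follows. Dess–Martin oxidation gives 2-[3,4-dimethoxy-5-(methoxymethoxy)phenyl]-6,7-dimethoxybenzofuran-3(2H)-one F8, which is kept under argon. Soft enolisation and O-silylation (Et3SiOTf, Et3N, CH2Cl2, 0 °C) bring it back to the route at 9.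

**Further compounds**
F1 | step 7 | (E)-1-(2-hydroxy-3,4-dimethoxyphenyl)-3-[3,4-dimethoxy-5-(methoxymethoxy)phenyl]prop-2-en-1-one | COc1ccc(C(=O)/C=C/c2cc(OC)c(OC)c(OCOC)c2)c(O)c1OC
F2 | step 7 | rac-2-[3,4-dimethoxy-5-(methoxymethoxy)phenyl]-7,8-dimethoxy-2,3-dihydro-4H-chromen-4-one | COc1cc(C2CC(=O)c3ccc(OC)c(OC)c3O2)cc(OCOC)c1OC
F3 | step 7 | (2R)-2-[3,4-dimethoxy-5-(methoxymethoxy)phenyl]-7,8-dimethoxy-2,3-dihydro-4H-chromen-4-one | COc1cc([C@H]2CC(=O)c3ccc(OC)c(OC)c3O2)cc(OCOC)c1OC
F4 | step 9 | 2-[3,4-dimethoxy-5-(methoxymethoxy)phenyl]-7,8-dimethoxy-4H-chromen-4-one | COc1cc(-c2cc(=O)c3ccc(OC)c(OC)c3o2)cc(OCOC)c1OC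
F5 | step 9 | (2S,4S)-2-[3,4-dimethoxy-5-(methoxymethoxy)phenyl]-7,8-dimethoxy-3,4-dihydro-2H-chromen-4-ol | COc1cc([C@@H]2C[C@H](O)c3ccc(OC)c(OC)c3O2)cc(OCOC)c1OC
F6 | step 6 | 1-{[3,4-dimethoxy-5-(methoxymethoxy)phenyl]methyl}tetrahydrothiophenium bromide | COc1cc(C[S+]2CCCC2)cc(OCOC)c1OC.[Br-]
F7 | step 6 | 2-[3,4-dimethoxy-5-(methoxymethoxy)phenyl]-6,7-dimethoxy-2,3-dihydrobenzofuran-3-ol (racemic diastereomer mixture) | COc1cc(C2Oc3c(OC)c(OC)ccc3C2O)cc(OCOC)c1OC
F8 | step 6 | 2-[3,4-dimethoxy-5-(methoxymethoxy)phenyl]-6,7-dimethoxybenzofuran-3(2H)-one (racemic) | COc1cc(C2Oc3c(OC)c(OC)ccc3C2=O)cc(OCOC)c1OC
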